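## Structural features

The target is a daucane diester in which a cyclopentane (C1–C2–C3–C4–C5) and a cycloheptene (C1–C5–C6–C7–C8=C9–C10) share the C1–C5 bond as a trans-fused hydroazulene; β is the face of the angular methyl on C1. Five stereocentres form one unbroken chain: C4 (β-OH, α-isopropyl), C5 (α-H) and C6 (α-O) on one side of the ring fusion, quaternary C1 (β-methyl) and C10 (β-O) on the other. Re-reading the SMILES confirms 4β-OH, 5α-H, 6α-(4-hydroxybenzoyloxy) and 10β-angeloyloxy, with the vinylic methyl on C8. The fragile parts are the angelate (it slips to the tiglate under nucleophilic or basic catalysis), the allylic C10–O bond, the free phenol, and the C4 carbinol, which is β to C6 and invites retro-aldol cleavage or dehydration whenever C6 is a carbonyl. The real difficulties are the quaternary C1 next to the ring-fusion methine C5, the trans fusion, and telling the C6 and C10 oxygens apart. The key step uses the pattern of the five-membered ring: oxygenated C4, then C5 with the one-carbon branch C6, then quaternary C1 with methyl and C10. This is the signature of β-vinylation and α-hydroxymethylation of 3-methylcyclopent-2-en-1-one, with the ketone carbon as C4.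

## Logic of the disconnections

29 to 28: the two O–Si bonds (C4–O and aryl–O) are cut last. Both free hydroxyls stay masked until the two esters are in place, which removes any question of which oxygen is acylated. The forward step must cleave silicon without isomerising the Z-alkene of the C10 ester or moving an acyl group.

28 to 25 and 26: the C10 O–acyl bond. The Z-2-methylbut-2-enoyl unit is the most isomerisation-prone part, so it enters as late as possible. The forward step must acylate a hindered allylic alcohol next to a quaternary carbon with no Z to E leakage.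

25 to 24: the C10–H bond. Going back to the ketone removes the C10 stereocentre and makes C8=C9 part of an enone, which explains the position of the double bond. The forward step must deliver hydride 1,2 and from the α face.

24 to 19 and 22 (22 from 20): the C6 O–acyl bond. At this stage C6 is an alcohol and C10 a ketone, so the two oxygens differ in oxidation level and need no selective protection. The forward step must acylate a crowded secondary alcohol without base-induced loss of the ester across the enone.

19 to 17: the C6–C7 bond. Opening the seven-membered ring removes the ring and the C6 stereocentre and leaves a monocyclic keto-aldehyde. The forward closure must use the alkene terminus C7 as nucleophile (not the enolisable C9), must place oxygen α at C6, and must leave the alkene at C8=C9; conjugation with the C10 ketone is what guides the last point.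

17 to 16 to 15: redox and protecting-group adjustment at C6 and C10. Both carbonyls are traced to carbinols so that they can be unveiled together, the C6 one through its silyl ether. The forward steps need a primary silyl ether to be cleaved beside a tertiary one, and an oxidation that neither conjugates the β,γ-alkene nor epimerises C5.

15 to 12 and 13: the C9–C10 bond. One reagent brings C7, C8, C9 and the C8 methyl. The forward step is an addition to a neopentyl aldehyde; no control is needed at C10 because it is oxidised later.

12 to 11: the C10=O bond is traced to C10=CH2. A vinyl group carries C10 unharmed through the organometallic step at C4. The forward ozonolysis needs the vinyl group to be the only alkene present.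

11 to 10 to 7 and 8: the C4 O–Si bond, then the C4–isopropyl bond. This removes the C4 stereocentre and three carbons. The forward addition must reach a hindered, enolisable ketone from the α face, anti to the C5 side chain, without enolisation or reduction.

7 to 6 to 1, 2 and 3: the O–Si bond, then the C1–C10 and C5–C6 bonds together. Two C–C bonds and two stereocentres fall away in one operation and three commercial compounds remain. The forward step must create the quaternary C1 enantioselectively and put C6 trans to C10 at C5.

## Other disconnections considered

Alternative 1: The cut runs through C1–C5 and C6–C7, with the cyclopropane bond C7–C9 as a third bond that changes. A terminal alkyne C5≡C6 on C4 and a vinylcyclopropane C1=C10–C9(C8)(C7), linked through C2–C3, would combine under [Rh(CO)2Cl]2 in an intramolecular (5+2) cycloaddition to give dauca-5,9-dien-4-ol triethylsilyl ether A1. C4 with its hydroxyl and isopropyl group would come intact from (S)-terpinen-4-ol A2 after cleavage of its ring alkene.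
- In its favour: both rings close in one catalytic step, where step 1 of the chosen plan closes none; on ring construction the alternative is better. C4 needs no organometallic addition to a hindered ketone and raises no facial question; on C4 it is also better.
- Against it: the quaternary C1 would arise from a fully substituted alkene terminus, a slow substrate class for this cycloaddition, and its configuration would rest on 1,3-induction from C4 across the forming ring. The methyl-bearing cyclopropane must be a single stereoisomer and must open at its less substituted bond. A1 has neither ring oxygen: C5=C6 must be hydrated from the α face, and C9=C10 must be oxidised with allylic transposition to give C8=C9 and a β-oxygen at C10. Commercial A2 is often not enantiopure.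
- Comparison: structurally the alternative maps the carbon skeleton more directly. Mechanistically it is one metallacycle-based event against a conjugate addition plus aldol. It is weaker at C1, C6 and C10, where the chosen plan uses catalyst control and carbonyl-guided cyclic substrates. In step count the two should be about equal, because precursor assembly and the late oxidations offset the one-step bicyclisation.

Alternative 2: The cut is the single bond C1–C5. Rh2(OAc)4 would decompose methyl (6S)-2-diazo-6-methyl-3-oxo-7-(pivaloyloxy)heptanoate A4, and the carbenoid at C5 would insert into the tertiary C1–H bond with retention. The product would be methyl 5-methyl-2-oxo-5-(pivaloyloxymethyl)cyclopentane-1-carboxylate A3.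
- In its favour: C1 is transferred stereospecifically from a stereocentre available in enantiopure form, so no catalyst has to discriminate the faces of a five-membered enone; on C1 the alternative is better. In A3 the C5 ester is a freely equilibrating β-keto ester between methyl and the clearly larger pivaloyloxymethyl group, so C6 trans to C10 is better secured than between methyl and vinyl; on C5 it is better too. 1,5-Insertion into a tertiary C–H bond is a well-behaved reaction class.
- Against it: A4 needs about five steps, and the key step forms one C–C bond instead of two. The β-keto ester would be deprotonated by the isopropyl nucleophile, so the ester must be reduced and protected and C4 taken through a reduction and reoxidation before the addition. C10 arrives as a protected alcohol, two steps from the aldehyde instead of one.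
- Comparison: after these adjustments the alternative meets the chosen route near 11 and is equal from there on. Overall it should be five to six steps longer. Both mechanisms are established; the alternative is the more predictable in stereochemistry, the chosen plan the more economical.

Alternative 3: The cut runs through C6–C7 and C9–C10. Indium powder and 3-iodo-2-(iodomethyl)prop-1-ene A7 would allylate the dialdehyde A6 twice, first intermolecularly and then intramolecularly. This would close the seven-membered ring as 8-methylene-4-triethylsilyloxydaucane-6,10-diol A5.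
- In its favour: the ring and both oxygenated carbons form in one operation, and A6 lies two steps from 12; at the ring closure the alternative is better in step economy (one step against steps 6 to 9). The conditions are mild, and no β,γ-unsaturated ketone has to be handled.
- Against it: two carbinol stereocentres (C6 and C10) form without an evident controlling element. The two secondary hydroxyls of A5 are similar and must be told apart for two different esters, whereas the chosen plan keeps them at different oxidation levels. The exocyclic alkene must move into the ring towards C9 and not C7 with no C10 carbonyl to direct it. Oligomerisation competes with the second, ring-closing allylation.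
- Comparison: structurally both plans close the same two bonds of the seven-membered ring, and both rely on an allyl-type nucleophile adding to an aldehyde. The alternative is two to three steps shorter if its selectivities hold; the chosen plan is longer but assigns each stereocentre and the alkene position to a controlling feature.

Key step: step 1

Remark on the chemistry: methyl and vinyl on C1 shield the two faces of C5 almost equally, so step 1 is planned on the expectation that both C5 epimers form and that the wanted one (C6 cis to the methyl, trans to vinyl) is separated as silyl ether 7.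

## Route

Step 1
Reactants: 1 3-methylcyclopent-2-en-1-one; 2 vinylmagnesium bromide; 3 formaldehyde
Product: 6 (2S,3R)-3-ethenyl-2-(hydroxymethyl)-3-methylcyclopentan-1-one, via dimethyl(vinyl)aluminium 4 (not isolated), via aluminium enolate 5 (not isolated)
Conditions: 2, Me2AlCl, Et2O, 0 °C; Cu(OTf)2 (10 mol %), chiral BINOL-derived phosphoramidite (20 mol %), 1, Et2O, −30 → 0 °C; 3 (monomeric, THF), −78 → −40 °C; aq. Rochelle salt
Reagents that add atoms: none
Why: The alane reduces Cu(OTf)2 to a monovalent copper–phosphoramidite complex, vinyl passes from aluminium to copper, the aluminium-activated enone forms a π-complex, and oxidative addition at C1 to a trivalent copper σ-complex followed by reductive elimination forms C1–C10 and releases the dimethylaluminium enolate 5. Enolate 5 then adds to formaldehyde at C5 through a closed, aluminium-centred six-membered aldol transition state, forming C5–C6. The closest known reaction type is the copper-catalysed asymmetric conjugate addition of alkenylalanes to 3-substituted cycloalkenones with aldol trapping of the aluminium enolate. No ring is closed. C1 is controlled by the chiral ligand, whose enantiomer is chosen to deliver vinyl to the α face (methyl β). C5 is controlled only by the two C1 substituents, formaldehyde approaching anti to the one that shields more, and since methyl and vinyl are nearly equal the bias is expected to be weak, hence the separation at 7. The step needs vinyl rather than methyl transfer (sp2 groups pass from aluminium to copper faster), 1,4- rather than 1,2-addition (copper catalysis), and hydroxymethylation at C5 rather than C3 (the enolate is formed regiospecifically and is trapped cold before it can equilibrate).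

Step 2
Reactants: 6 (2S,3R)-3-ethenyl-2-(hydroxymethyl)-3-methylcyclopentan-1-one
Product: 7 (2S,3R)-3-ethenyl-3-methyl-2-[(triethylsilyloxy)methyl]cyclopentan-1-one
Conditions: TESCl, imidazole, CH2Cl2, 0 °C; chromatographic removal of the C5 epimer
Reagents that add atoms: chlorotriethylsilane, CC[Si](CC)(CC)Cl
Why: Imidazole-mediated silylation of the primary alcohol blocks retro-aldol and dehydration of the β-hydroxy ketone before the organometallic step. The conditions do not enolise the ketone, so no stereocentre is touched.

Step 3
Reactants: 7 (2S,3R)-3-ethenyl-3-methyl-2-[(triethylsilyloxy)methyl]cyclopentan-1-one; 8 isopropylmagnesium chloride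
Product: 10 (1R,2S,3R)-3-ethenyl-3-methyl-1-(propan-2-yl)-2-[(triethylsilyloxy)methyl]cyclopentan-1-ol, via isopropylcerium dichloride 9 (not isolated)
Conditions: CeCl3 (anhydrous), THF, rt; 8, 0 °C; then 7, −78 → −40 °C; aq. NH4Cl
Reagents that add atoms: none
Why: Imamoto-type organocerium 1,2-addition: the weakly basic, oxophilic reagent adds to the hindered, enolisable ketone without enolisation, β-elimination of the silyloxy group or β-hydride reduction. Methyl and vinyl on C1 balance each other across the ring, so the adjacent C5 side chain (β) decides: isopropyl enters from the α face, anti to CH2OSi, giving the 4β-hydroxyl.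

Step 4
Reactants: 10 (1R,2S,3R)-3-ethenyl-3-methyl-1-(propan-2-yl)-2-[(triethylsilyloxy)methyl]cyclopentan-1-ol
Product: 11 triethyl{[(1R,2S,3R)-3-ethenyl-3-methyl-1-(propan-2-yl)-2-[(triethylsilyloxy)methyl]cyclopentyl]oxy}silane
Conditions: TESOTf, 2,6-lutidine, CH2Cl2, −78 → 0 °C
Reagents that add atoms: triethylsilyl trifluoromethanesulfonate, CC[Si](CC)(CC)OS(=O)(=O)C(F)(F)F
Why: Silyl triflate silylation of a hindered tertiary alcohol. The C4 ether closes the retro-aldol and dehydration pathways that a free β-hydroxyl would open once C6 is an aldehyde, and its tertiary, isopropyl-flanked position lets it outlast the later methanolysis of the primary silyl ether.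

Step 5
Reactants: 11 triethyl{[(1R,2S,3R)-3-ethenyl-3-methyl-1-(propan-2-yl)-2-[(triethylsilyloxy)methyl]cyclopentyl]oxy}silane
Product: 12 (1S,2S,3R)-1-methyl-3-(propan-2-yl)-3-(triethylsilyloxy)-2-[(triethylsilyloxy)methyl]cyclopentane-1-carbaldehyde
Conditions: O3, CH2Cl2, −78 °C; PPh3, −78 °C → rt
Reagents that add atoms: ozone, [O-][O+]=O
Why: Ozonolysis with reductive work-up (Criegee mechanism) cleaves the only C=C bond. The aldehyde sits on the quaternary C1 and cannot enolise, and silyl ethers are inert to ozone at −78 °C.

Step 6
Reactants: 12 (1S,2S,3R)-1-methyl-3-(propan-2-yl)-3-(triethylsilyloxy)-2-[(triethylsilyloxy)methyl]cyclopentane-1-carbaldehyde; 13 3-chloro-2-methylprop-1-ene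
Product: 15 3-methyl-1-[(1S,2S,3R)-1-methyl-3-(propan-2-yl)-3-(triethylsilyloxy)-2-[(triethylsilyloxy)methyl]cyclopentyl]but-3-en-1-ol (both C10 epimers), via methallylmagnesium chloride 14 (not isolated)
Conditions: 13, Mg, THF, 0 °C; then 12, −78 → 0 °C; aq. NH4Cl
Reagents that add atoms: none
Why: Grignard 1,2-addition of the allyl-type reagent to the hindered, non-enolisable neopentyl aldehyde forms C9–C10; allylic transposition is degenerate for this symmetric unit. The new C10 centre is not controlled and need not be, since step 8 oxidises it.

Step 7
Reactants: 15 3-methyl-1-[(1S,2S,3R)-1-methyl-3-(propan-2-yl)-3-(triethylsilyloxy)-2-[(triethylsilyloxy)methyl]cyclopentyl]but-3-en-1-ol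
Product: 16 1-[(1S,2S,3R)-2-(hydroxymethyl)-1-methyl-3-(propan-2-yl)-3-(triethylsilyloxy)cyclopentyl]-3-methylbut-3-en-1-ol
Conditions: PPTS (cat.), MeOH/CH2Cl2, 0 °C
Reagents that add atoms: none
Why: Acid-catalysed methanolysis of silyl ethers is governed by access to silicon, so the primary C6 ether is cleaved and the tertiary, isopropyl-flanked C4 ether is kept. PPTS is too weak to ionise the tertiary or homoallylic centres.

Step 8
Reactants: 16 1-[(1S,2S,3R)-2-(hydroxymethyl)-1-methyl-3-(propan-2-yl)-3-(triethylsilyloxy)cyclopentyl]-3-methylbut-3-en-1-ol
Product: 17 (1R,2S,5R)-2-methyl-2-(3-methylbut-3-enoyl)-5-(propan-2-yl)-5-(triethylsilyloxy)cyclopentane-1-carbaldehyde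
Conditions: Dess–Martin periodinane (3 equiv), NaHCO3, CH2Cl2, 0 °C → rt
Reagents that add atoms: none
Why: Dess–Martin oxidation converts both carbinols in one operation under neutral, buffered conditions. It is chosen because it leaves the β,γ-unsaturated ketone unconjugated and C5 (now α to an aldehyde) unepimerised, which an amine-based oxidation would put at risk; a lactol between the two arms is not expected because they are trans on the cyclopentane.

Step 9
Reactants: 17 (1R,2S,5R)-2-methyl-2-(3-methylbut-3-enoyl)-5-(propan-2-yl)-5-(triethylsilyloxy)cyclopentane-1-carbaldehyde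
Product: 19 6α-hydroxy-4β-(triethylsilyloxy)dauc-8-en-10-one, via exocyclic alkene isomer 18 (not isolated)
Conditions: Me2AlCl (2 equiv), CH2Cl2, −78 → −30 °C; aq. Rochelle salt; then DBU (0.2 equiv), CH2Cl2, 0 °C
Reagents that add atoms: none
Why: Lewis acid-promoted intramolecular carbonyl-ene (Prins-type) cyclisation, of the kind with the tether on the central carbon of the ene unit, closes the seven-membered ring by C6–C7 bond formation; catalytic DBU then moves the exocyclic alkene of 18 into conjugation with the C10 ketone through the dienolate, converging on 19. In the chair-like transition state the aluminium-bound oxygen should take the pseudo-equatorial site, because the pseudo-axial one is syn to both the C1 methyl and the C4 silyloxy group; this corresponds to 6α-O. The trans ring fusion follows from the trans arms on C1 and C5.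

Step 10
Reactants: 20 4-hydroxybenzoic acid
Product: 22 4-(tert-butyldimethylsilyloxy)benzoic acid, via bis-silyl ester 21 (not isolated)
Conditions: TBSCl (2.3 equiv), imidazole, DMF, rt; then AcOH/THF/H2O, rt
Reagents that add atoms: tert-butyldimethylsilyl chloride, CC(C)(C)[Si](C)(C)Cl
Why: Exhaustive silylation followed by selective hydrolysis of the far more labile silyl ester leaves the aryl silyl ether. This is a standard protection sequence with no stereochemistry involved.

Step 11
Reactants: 19 6α-hydroxy-4β-(triethylsilyloxy)dauc-8-en-10-one; 22 4-(tert-butyldimethylsilyloxy)benzoic acid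
Product: 24 6α-[4-(tert-butyldimethylsilyloxy)benzoyloxy]-4β-(triethylsilyloxy)dauc-8-en-10-one, via aroyl mixed anhydride 23 (not isolated)
Conditions: 22, 2,4,6-Cl3C6H2COCl, Et3N, THF, rt; then 19, DMAP, toluene, rt → 50 °C
Reagents that add atoms: none
Why: Yamaguchi esterification: with DMAP as acyl-transfer catalyst the alcohol attacks the unhindered aroyl carbonyl of the mixed anhydride and not the di-ortho-chlorinated one. The bases are too weak to deprotonate the γ-position of the enone, so the new ester is not lost by vinylogous elimination, and O-acylation leaves C6 untouched.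

Step 12
Reactants: 24 6α-[4-(tert-butyldimethylsilyloxy)benzoyloxy]-4β-(triethylsilyloxy)dauc-8-en-10-one
Product: 25 6α-[4-(tert-butyldimethylsilyloxy)benzoyloxy]-4β-(triethylsilyloxy)dauc-8-en-10β-ol
Conditions: NaBH4, CeCl3·7H2O, MeOH, −78 → −40 °C
Reagents that add atoms: none
Why: Luche reduction: the cerium-modified borohydride reduces the enone 1,2. Hydride should approach C10 anti to the axial angular methyl on the adjacent C1, that is from the α face, as in the reduction of ketones next to an angular methyl in steroids and decalones, giving the 10β-alcohol cis to the methyl.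

Step 13
Reactants: 25 6α-[4-(tert-butyldimethylsilyloxy)benzoyloxy]-4β-(triethylsilyloxy)dauc-8-en-10β-ol; 26 angelic acid
Product: 28 10β-angeloyloxy-6α-[4-(tert-butyldimethylsilyloxy)benzoyloxy]-4β-(triethylsilyloxy)dauc-8-ene, via angeloyl mixed anhydride 27 (not isolated)
Conditions: 26, 2,4,6-Cl3C6H2COCl, Et3N, toluene, rt; then 25, toluene, 80 °C
Reagents that add atoms: none
Why: Thermal acyl transfer from the mixed 2,4,6-trichlorobenzoic angelic anhydride without a nucleophilic catalyst is the established way to esterify hindered alcohols with retention of the Z geometry, since the slip to tiglate runs through conjugate addition of nucleophilic catalysts. Attack occurs at the less shielded angeloyl carbonyl, and C10–OH is the only free hydroxyl.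

Step 14
Reactants: 28 10β-angeloyloxy-6α-[4-(tert-butyldimethylsilyloxy)benzoyloxy]-4β-(triethylsilyloxy)dauc-8-ene
Product: 29 10β-angeloyloxy-4β-hydroxy-6α-(4-hydroxybenzoyloxy)dauc-8-ene (target CNP0273650.10)
Conditions: HF·pyridine, pyridine, THF, 0 °C → rt
Reagents that add atoms: none
Why: Fluoride-driven Si–O cleavage removes the tertiary triethylsilyl ether and the aryl tert-butyldimethylsilyl ether. Pyridine-buffered HF is not basic enough to isomerise the angelate or trigger acyl migration, and not acidic enough to ionise the allylic C10 ester.

## Compound list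

1 | 3-methylcyclopent-2-en-1-one | CC1=CC(=O)CC1 | starting material
2 | vinylmagnesium bromide | C=C[Mg]Br | starting material
3 | formaldehyde | C=O | starting material
4 | dimethyl(vinyl)aluminium | C=C[Al](C)C | intermediate (not isolated)
5 | dimethylaluminium (R)-3-ethenyl-3-methylcyclopent-1-en-1-olate | C[Al](C)OC1=C[C@@](C)(C=C)CC1 | intermediate (not isolated)
6 | (2S,3R)-3-ethenyl-2-(hydroxymethyl)-3-methylcyclopentan-1-one | OC[C@@H]1[C@@](C)(C=C)CCC1=O | intermediate
7 | (2S,3R)-3-ethenyl-3-methyl-2-[(triethylsilyloxy)methyl]cyclopentan-1-one | CC[Si](CC)(CC)OC[C@@H]1[C@@](C)(C=C)CCC1=O | intermediate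
8 | isopropylmagnesium chloride | CC(C)[Mg]Cl | starting material
9 | isopropylcerium dichloride | CC(C)[Ce](Cl)Cl | intermediate (not isolated)
10 | (1R,2S,3R)-3-ethenyl-3-methyl-1-(propan-2-yl)-2-[(triethylsilyloxy)methyl]cyclopentan-1-ol | CC[Si](CC)(CC)OC[C@@H]1[C@@](C)(C=C)CC[C@@]1(O)C(C)C | intermediate
11 | triethyl{[(1R,2S,3R)-3-ethenyl-3-methyl-1-(propan-2-yl)-2-[(triethylsilyloxy)methyl]cyclopentyl]oxy}silane | CC[Si](CC)(CC)OC[C@@H]1[C@@](C)(C=C)CC[C@@]1(O[Si](CC)(CC)CC)C(C)C | intermediate
12 | (1S,2S,3R)-1-methyl-3-(propan-2-yl)-3-(triethylsilyloxy)-2-[(triethylsilyloxy)methyl]cyclopentane-1-carbaldehyde | CC[Si](CC)(CC)OC[C@@H]1[C@@](C)(C=O)CC[C@@]1(O[Si](CC)(CC)CC)C(C)C | intermediate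
13 | 3-chloro-2-methylprop-1-ene | C=C(C)CCl | starting material
14 | (2-methylprop-2-en-1-yl)magnesium chloride | C=C(C)C[Mg]Cl | intermediate (not isolated)
15 | 3-methyl-1-[(1S,2S,3R)-1-methyl-3-(propan-2-yl)-3-(triethylsilyloxy)-2-[(triethylsilyloxy)methyl]cyclopentyl]but-3-en-1-ol (both C10 epimers) | CC[Si](CC)(CC)OC[C@@H]1[C@@](C)(C(O)CC(C)=C)CC[C@@]1(O[Si](CC)(CC)CC)C(C)C | intermediate
16 | 1-[(1S,2S,3R)-2-(hydroxymethyl)-1-methyl-3-(propan-2-yl)-3-(triethylsilyloxy)cyclopentyl]-3-methylbut-3-en-1-ol | OC[C@@H]1[C@@](C)(C(O)CC(C)=C)CC[C@@]1(O[Si](CC)(CC)CC)C(C)C | intermediate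
17 | (1R,2S,5R)-2-methyl-2-(3-methylbut-3-enoyl)-5-(propan-2-yl)-5-(triethylsilyloxy)cyclopentane-1-carbaldehyde | O=C[C@@H]1[C@@](C)(C(=O)CC(C)=C)CC[C@@]1(O[Si](CC)(CC)CC)C(C)C | intermediate
18 | 6α-hydroxy-4β-(triethylsilyloxy)dauc-8(14)-en-10-one | O=C1CC(=C)C[C@H](O)[C@@H]2[C@]1(C)CC[C@@]2(O[Si](CC)(CC)CC)C(C)C | intermediate (not isolated)
19 | 6α-hydroxy-4β-(triethylsilyloxy)dauc-8-en-10-one | O=C1C=C(C)C[C@H](O)[C@@H]2[C@]1(C)CC[C@@]2(O[Si](CC)(CC)CC)C(C)C | intermediate
20 | 4-hydroxybenzoic acid | OC(=O)c1ccc(O)cc1 | starting material
21 | tert-butyldimethylsilyl 4-(tert-butyldimethylsilyloxy)benzoate | CC(C)(C)[Si](C)(C)OC(=O)c1ccc(O[Si](C)(C)C(C)(C)C)cc1 | intermediate (not isolated)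
22 | 4-(tert-butyldimethylsilyloxy)benzoic acid | OC(=O)c1ccc(O[Si](C)(C)C(C)(C)C)cc1 | intermediate
23 | 4-(tert-butyldimethylsilyloxy)benzoic 2,4,6-trichlorobenzoic anhydride | O=C(OC(=O)c1c(Cl)cc(Cl)cc1Cl)c1ccc(O[Si](C)(C)C(C)(C)C)cc1 | intermediate (not isolated)
24 | 6α-[4-(tert-butyldimethylsilyloxy)benzoyloxy]-4β-(triethylsilyloxy)dauc-8-en-10-one | O=C1C=C(C)C[C@H](OC(=O)c3ccc(O[Si](C)(C)C(C)(C)C)cc3)[C@@H]2[C@]1(C)CC[C@@]2(O[Si](CC)(CC)CC)C(C)C | intermediate
25 | 6α-[4-(tert-butyldimethylsilyloxy)benzoyloxy]-4β-(triethylsilyloxy)dauc-8-en-10β-ol | O[C@H]1C=C(C)C[C@H](OC(=O)c3ccc(O[Si](C)(C)C(C)(C)C)cc3)[C@@H]2[C@]1(C)CC[C@@]2(O[Si](CC)(CC)CC)C(C)C | intermediate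
26 | angelic acid, (Z)-2-methylbut-2-enoic acid | C/C=C(/C)C(=O)O | starting material
27 | (Z)-2-methylbut-2-enoic 2,4,6-trichlorobenzoic anhydride | C/C=C(/C)C(=O)OC(=O)c1c(Cl)cc(Cl)cc1Cl | intermediate (not isolated)
28 | 10β-angeloyloxy-6α-[4-(tert-butyldimethylsilyloxy)benzoyloxy]-4β-(triethylsilyloxy)dauc-8-ene | C/C=C(/C)C(=O)O[C@H]1C=C(C)C[C@H](OC(=O)c3ccc(O[Si](C)(C)C(C)(C)C)cc3)[C@@H]2[C@]1(C)CC[C@@]2(O[Si](CC)(CC)CC)C(C)C | intermediate
29 | 10β-angeloyloxy-4β-hydroxy-6α-(4-hydroxybenzoyloxy)dauc-8-ene; [(3R,3aS,4S,8S,8aS)-3-hydroxy-4-(4-hydroxybenzoyloxy)-6,8a-dimethyl-3-(propan-2-yl)-1,2,3,3a,4,5,8,8a-octahydroazulen-8-yl] (Z)-2-methylbut-2-enoate | C/C=C(/C)C(=O)O[C@H]1C=C(C)C[C@H](OC(=O)c2ccc(O)cc2)[C@@H]2[C@]1(C)CC[C@@]2(O)C(C)C | target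

## Step count and least certain steps

Total step count: 14 (13 in the main line and one for the acid 22). Longest linear sequence: 13 steps, from 1 to 29 through steps 1 to 9 and 11 to 14.

Step 1 (key step). Two processes may fail. Enantioface discrimination at the β-carbon may be insufficient, because five-membered enones are the less favourable ring size for this catalyst class and the aluminium enolate may react sluggishly with formaldehyde. Facial selectivity at C5 may be poor, because methyl and vinyl shield almost equally; this would halve the throughput of the first step and leave an epimer to remove. Fallback, setting out from 1 and 3: hydroalumination of trimethylsilylacetylene with i-Bu2AlH gives diisobutyl[1-(trimethylsilyl)ethenyl]aluminium F1. Its conjugate addition to 1 with Cu(OTf)2 and a chiral sulfonate-bearing N-heterocyclic carbene ligand, a combination with precedent on five-membered enones, followed by the same trapping with 3, should give the silylated aldol F2. Its bulky 1-silylvinyl group leaves only the face of C5 anti to it open. Protodesilylation (CF3CO2H, CH2Cl2, 0 °C, then NaHCO3/MeOH) returns to the route at 6.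

Step 9. Enolisation of the β,γ-unsaturated ketone towards C9 may lead to aldol closure of a five-membered ring instead of the ene reaction. The alkene may conjugate before cyclisation, the face of the aldehyde may be poorly selected at C6, and the base treatment may drive the alkene on towards C7. Fallback, setting out from 12 and closing the ring by metathesis: addition of 2 to 12 gives the allylic alcohol F3. PPTS in methanol gives the diol F4, and Dess–Martin oxidation gives the vinyl ketone aldehyde F5. Aldehyde-selective allylboration with 2-methylallylboronic acid pinacol ester gives the homoallylic alcohol F6. Ring-closing metathesis with second-generation Grubbs catalyst forms C8=C9 directly and comes back to the route at 19.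

Step 11. Acylation may be slow because the C6 hydroxyl lies close to the C4 silyl ether, and forcing it risks elimination across the enone. Fallback, setting out from 19 with a changed protecting-group plan: HF·pyridine removes the tertiary silyl ether to give the diol enone F7. Its secondary C6 hydroxyl is acylated with 23 beside the inert tertiary one to give the ester F8. Luche reduction gives the diol ester F9, and acylation with 27 gives the angelate F10. HF·pyridine then frees the phenol and the route is rejoined at 29.

Step 12. Hydride may approach from the β face if the seven-membered enone adopts a conformation in which the C1 methyl no longer shields that face. Fallback, setting out from 24: reagent-controlled reduction with a CBS oxazaborolidine and catecholborane, the catalyst enantiomer being chosen for α-face delivery, returns to the route at 25 and makes no new compound.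

Step 13. The angeloyl unit may isomerise from Z to E, acyl transfer to the neopentyl-type allylic alcohol may be slow, and prolonged heating may ionise the allylic centre. Fallback, setting out from 25 and building the Z-alkene after the ester bond: 2-[bis(2,2,2-trifluoroethoxy)phosphoryl]propanoic acid F11 (from its methyl ester) is coupled to 25 with DCC and DMAP to give the phosphonate ester F12. Still–Gennari olefination with acetaldehyde (KHMDS, 18-crown-6, THF, −78 °C) gives the Z-2-methylbut-2-enoate and returns to the route at 28.

## Further compounds

F1 | step 1 | diisobutyl[1-(trimethylsilyl)ethenyl]aluminium | C=C([Si](C)(C)C)[Al](CC(C)C)CC(C)C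
F2 | step 1 | (2S,3S)-2-(hydroxymethyl)-3-methyl-3-[1-(trimethylsilyl)ethenyl]cyclopentan-1-one | OC[C@@H]1[C@@](C)(C(=C)[Si](C)(C)C)CCC1=O
F3 | step 9 | 1-[(1S,2S,3R)-1-methyl-3-(propan-2-yl)-3-(triethylsilyloxy)-2-[(triethylsilyloxy)methyl]cyclopentyl]prop-2-en-1-ol (both C10 epimers) | CC[Si](CC)(CC)OC[C@@H]1[C@@](C)(C(O)C=C)CC[C@@]1(O[Si](CC)(CC)CC)C(C)C
F4 | step 9 | 1-[(1S,2S,3R)-2-(hydroxymethyl)-1-methyl-3-(propan-2-yl)-3-(triethylsilyloxy)cyclopentyl]prop-2-en-1-ol | OC[C@@H]1[C@@](C)(C(O)C=C)CC[C@@]1(O[Si](CC)(CC)CC)C(C)C
F5 | step 9 | (1R,2S,5R)-2-methyl-2-(prop-2-enoyl)-5-(propan-2-yl)-5-(triethylsilyloxy)cyclopentane-1-carbaldehyde | O=C[C@@H]1[C@@](C)(C(=O)C=C)CC[C@@]1(O[Si](CC)(CC)CC)C(C)C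
F6 | step 9 | 1-[(1S,2S,3R)-2-[(1S)-1-hydroxy-3-methylbut-3-en-1-yl]-1-methyl-3-(propan-2-yl)-3-(triethylsilyloxy)cyclopentyl]prop-2-en-1-one | C=C(C)C[C@H](O)[C@@H]1[C@@](C)(C(=O)C=C)CC[C@@]1(O[Si](CC)(CC)CC)C(C)C
F7 | step 11 | 4β,6α-dihydroxydauc-8-en-10-one | O=C1C=C(C)C[C@H](O)[C@@H]2[C@]1(C)CC[C@@]2(O)C(C)C
F8 | step 11 | 6α-[4-(tert-butyldimethylsilyloxy)benzoyloxy]-4β-hydroxydauc-8-en-10-one | O=C1C=C(C)C[C@H](OC(=O)c3ccc(O[Si](C)(C)C(C)(C)C)cc3)[C@@H]2[C@]1(C)CC[C@@]2(O)C(C)C
F9 | step 11 | 6α-[4-(tert-butyldimethylsilyloxy)benzoyloxy]dauc-8-ene-4β,10β-diol | O[C@H]1C=C(C)C[C@H](OC(=O)c3ccc(O[Si](C)(C)C(C)(C)C)cc3)[C@@H]2[C@]1(C)CC[C@@]2(O)C(C)C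
F10 | step 11 | 10β-angeloyloxy-6α-[4-(tert-butyldimethylsilyloxy)benzoyloxy]dauc-8-en-4β-ol | C/C=C(/C)C(=O)O[C@H]1C=C(C)C[C@H](OC(=O)c3ccc(O[Si](C)(C)C(C)(C)C)cc3)[C@@H]2[C@]1(C)CC[C@@]2(O)C(C)C
F0 | step 12 | none | none
F11 | step 13 | 2-[bis(2,2,2-trifluoroethoxy)phosphoryl]propanoic acid | CC(C(=O)O)P(=O)(OCC(F)(F)F)OCC(F)(F)F
F12 | step 13 | 10β-{2-[bis(2,2,2-trifluoroethoxy)phosphoryl]propanoyloxy}-6α-[4-(tert-butyldimethylsilyloxy)benzoyloxy]-4β-(triethylsilyloxy)dauc-8-ene | CC(P(=O)(OCC(F)(F)F)OCC(F)(F)F)C(=O)O[C@H]1C=C(C)C[C@H](OC(=O)c3ccc(O[Si](C)(C)C(C)(C)C)cc3)[C@@H]2[C@]1(C)CC[C@@]2(O[Si](CC)(CC)CC)C(C)C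
A1 | alternative 1 | dauca-5,9-dien-4-ol triethylsilyl ether | C1=C[C@@H](C)CC=C2[C@]1(C)CC[C@@]2(O[Si](CC)(CC)CC)C(C)C
A2 | alternative 1 | (S)-terpinen-4-ol | CC1=CC[C@](O)(C(C)C)CC1
A3 | alternative 2 | methyl 5-methyl-2-oxo-5-(pivaloyloxymethyl)cyclopentane-1-carboxylate | COC(=O)[C@@H]1[C@@](C)(COC(=O)C(C)(C)C)CCC1=O
A4 | alternative 2 | methyl (6S)-2-diazo-6-methyl-3-oxo-7-(pivaloyloxy)heptanoate | COC(=O)C(=[N+]=[N-])C(=O)CC[C@H](C)COC(=O)C(C)(C)C
A5 | alternative 3 | 8-methylene-4-triethylsilyloxydaucane-6,10-diol | O[C@H]1CC(=C)C[C@H](O)[C@@H]2[C@]1(C)CC[C@@]2(O[Si](CC)(CC)CC)C(C)C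
A6 | alternative 3 | (1S,2R,3R)-1-methyl-3-(propan-2-yl)-3-(triethylsilyloxy)cyclopentane-1,2-dicarbaldehyde | O=C[C@@H]1[C@@](C)(C=O)CC[C@@]1(O[Si](CC)(CC)CC)C(C)C
A7 | alternative 3 | 3-iodo-2-(iodomethyl)prop-1-ene | C=C(CI)CI
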